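Abbreviations: TBS = tert-butyldimethylsilyl, TBDPS = tert-butyldiphenylsilyl, TMS = trimethylsilyl, MOM = methoxymethyl, Piv = pivaloyl.

## Analysis of the target

The target (42) is a germacranolide. Its ten-membered carbocycle (C1–C10) is bridged by an oxygen between C3 and C10, so that O, C10, C1, C2 and C3 form a 3(2H)-furanone (C1 ketone, C2=C3). A trans-fused α-methylene-γ-butyrolactone (C6–O–C12, C11=C13) sits on C6/C7, C8 carries an isobutyrate and C4 a hydroxymethyl group (C15).

There are four stereocentres. C6 (R), C7 (R) and C8 (R) are contiguous: H6 and H7 are anti, and the C8 oxygen lies on the side of the C7 side chain. The quaternary C10 (S) lies across the ring, its oxygen 1,3-syn to the C8 oxygen. Within the macrocycle C2=C3 is E (locked in the planar furanone) and C4=C5 is ring-cis (C3 and C6 on the same side).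

Sensitive functions are the α-methylene lactone (Michael acceptor), the vinylogous ester of the furanone, the allylic C6–O bond, and the C8 ester, whose carbonyl is within reach of any enolate formed at C11.

The synthesis is hard for three reasons: a strained medium ring holds an E and a ring-cis olefin side by side; the configuration of quaternary C10 must be related to C6–C8 across the ring; and three electrophilic groups must be handled late.

The strategy rests on one feature. C3 and C8 lie opposite each other in the ten-membered ring. A bond between them divides the carbocycle into a cyclohexene C3–C4=C5–C6–C7–C8, which already owns the ring-cis olefin and the contiguous stereocentres, and a bridge C2–C1···C10–C9. That is two alkenyl groups on neighbouring carbons with an oxygen on C8, the pattern of an oxy-Cope ring expansion.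

## Retrosynthetic reasoning

**Lactone (42 ⇒ 41 ⇒ 40).** The O–C12 bond is cut last because the methylene lactone is the most electrophilic group. Going forward, removal of the C6 and C15 silyl ethers of acid 40 frees hydroxy acid 41, which closes the five-membered lactone by itself.

**C11=C13 and C12 (40 ⇒ 39 ⇒ 37 ⇒ 36 ⇒ 35).** The methylene carbon is cut from the C12 aldehyde 37, not from a lactone. A lactone enolate at C11 would sit five atoms from the C8 ester carbonyl and attack it. A Mannich–elimination on the aldehyde needs only an amine base. Aldehyde 37 comes from the primary silyl ether of 35 by selective desilylation (36) and oxidation.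

**Furanone O–C3 bond (35 ⇒ 34).** The C10 oxygen is already in place, so the ring is closed by oxidative addition of the tertiary hydroxyl of dienone 34 to C3. The E geometry of C2=C3 puts that oxygen next to the hydrogen it replaces, and no separate dehydrogenation is needed.

**C1 carbonyl, C8 ester and C8 stereocentre (34 ⇒ 33 ⇒ 31 ⇒ 30 ⇒ 29).** The dienone comes from the allylic alcohol of diol 33. Both hydroxyls of 33 are released together from the bis-MOM ether 31. The ester comes from alcohol 30, and 30 from ketone 29 by a reagent-controlled reduction. C8 is the only stereocentre set after the ring is made.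

**Key disconnection (29 ⇒ 26).** The C1–C10 bond is cut and C3–C8 is drawn instead, which turns the ten-membered ketone into the cyclohexenol 26 with a (Z)-2-(methoxymethoxy)propenyl group on C8 and an alkenyl group on C3. Nowhere else does a single bond exchange convert the medium ring into a six-membered ring that already contains C4=C5, C6 and C7. The forward reaction has to form the ring, the E olefin and C10 in one operation.

**C1 oxygen and enol ether (26 ⇒ 25 ⇒ 23 ⇒ 22 ⇒ 21 ⇒ 20).** C1 must end as a ketone. An allylic oxidation of the rearranged diene at C1 could not be made regioselective: ene-type oxidants would sooner attack the trisubstituted C4=C5 olefin at C15, and radical oxidants the C6–H bond. C1 therefore enters the rearrangement already oxygenated, as the enol ether of side-chain aldehyde 23. The enol ether is made only after C8 is quaternary, with the tertiary hydroxyl masked as silyl ether 21 so that the aldehyde cannot close to a lactol.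

**C8–C9 bond (20 ⇒ 16 + 19).** The tertiary carbinol is cut to ketone 16 and alkenyl bromide 19. The C3 substituent is still a saturated chain at this stage, so 16 is an ordinary β,γ-unsaturated ketone and not a doubly allylic one.

**C8 carbonyl and C15 (16 ⇒ 14 ⇒ 13 ⇒ 12).** The ketone is a nitro group in disguise (Nef reaction), and the protected C15 alcohol is the reduced formyl group of enal 12.

**Cyclohexene ring (12 ⇒ 6 + 10; 6 ⇒ 5 + 4).** C3–C8 and C4=C5 are cut by a nitro-Michael/aldol condensation between nitro aldehyde 6 and enal 10, and C6–C7 by an enamine Michael addition of aldehyde 5 to nitroalkene 4. Each stage is under catalyst control. A single catalyst enantiomer for both stages would place the C3 and C7 chains trans. The two stages are therefore run separately with opposite catalyst enantiomers, which gives the cis arrangement that the rearrangement needs.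

**Building blocks (4 ⇒ 1 + 2; 10 ⇒ 8 + 9; 8 ⇒ 7; 19 ⇒ 17).** Nitroaldol condensation, cross-metathesis, acylation and enolate O-alkylation of commercial materials.

## Alternatives that were turned down

**Alternative 1: late carbonylative closure of the methylene lactone.**
- Disconnection: O–C12 and C11–C12 are cut, leaving the finished macrocycle A1 with a free C6 hydroxyl and an ethynyl group (C11≡C13) on C7.
- Forward step: PdCl2, PPh3 and SnCl2 under CO would turn the hydroxyl into an alkoxycarbonyl–palladium unit that adds across the alkyne and gives the methylene lactone A2, the target as its C15 silyl ether.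
- For: the most electrophilic group appears in one step at the end, with no enolate chemistry near the C8 ester. On this point it is stronger than the chosen route, which needs steps 22–26 for the same ring.
- Against: the step makes neither the carbocycle nor a stereocentre. The E/ring-cis diene, the furanone and C10 of A1 would all have to come from other, unspecified chemistry, and the propargylic C7 centre would have to be carried through it. The Lewis-acidic tin/palladium hydride medium would also have to spare the furanone, the ester and C4=C5.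
- Comparison: it solves the easy end of the problem. The chosen strategy spends its key step on the ring, the E olefin and C10 together and accepts a longer lactone endgame.

**Alternative 2: nitrile oxide cycloaddition closing the ring and a masked furanone.**
- Disconnection: C1–C2 and O–C3 are cut, leaving the open-chain aldoxime A3 with a terminal C2=C3 vinyl group.
- Forward step: NaOCl would oxidise the oxime to the nitrile oxide, which adds to the vinyl group and gives the bridged isoxazoline A4, closing the ten-membered ring.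
- For: C1 and C3 arrive oxidised in the same step that closes the ring. N–O cleavage (for example with Mo(CO)6), oxidation and cyclodehydration would give the furanone without any oxidative C–O bond formation on a diene. Here it is stronger than the chosen route, which must carry the C1 oxygen in as an enol ether and close the furanone oxidatively.
- Against: a ten-membered ring must close through a bridged transition state that places the C=N bond inside the medium ring. It does so in competition with dimerisation of a hindered tertiary nitrile oxide, so high dilution is needed and there is no conformational help. C10 in A3 is an acyclic tertiary ether and C4=C5 an acyclic trisubstituted olefin; each needs separate stereocontrolled chemistry.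
- Comparison: the chosen rearrangement is a unimolecular reorganisation of a six-membered ring, so ring strain is paid by enolate formation, not by entropy. It also sets C10 from an olefin geometry.

**Alternative 3: Ramberg–Bäcklund sulfur deletion forming C4=C5.**
- Disconnection: C4=C5 is cut with sulfur inserted, leaving the eleven-membered α-chloro sulfone A5.
- Forward step: KOt-Bu would remove the C4 proton, chloride is displaced to the episulfone, and SO2 is lost to give A6.
- For: ring closure is moved to a thioether stage, and S-alkylation to an eleven-membered ring is easier than any C–C closure of a ten-membered ring. The furanone can be complete beforehand. In plain reliability of the ring-forming event it is stronger than the chosen route.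
- Against: A6 carries C15 as a methyl group, so an allylic oxidation is still needed late, next to the furanone and with C6 competing. The strong base would meet a methyl ester with α-hydrogens and a C6 silyloxy group β to the sulfone-stabilised carbanion at C5. The geometry of the new trisubstituted olefin in the medium ring is not fixed by the mechanism. No stereocentre is made, and the sulfur needs three extra operations (install, oxidise, chlorinate).
- Comparison: the chosen strategy obtains the ring-cis olefin for free from a cyclohexene, with C15 at the right oxidation level, and uses its ring-forming step to set a stereocentre as well.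

Key step: step 16

Assumptions: germacrane locants are used for all intermediates (cyclohexene ring atoms are C3–C8). Elements that are destroyed later are carried as mixtures and left undefined in names and SMILES: C8 of 11–14, the C1=C2 geometry of 24–27, C1 of 28–33 and C11 of 38.

## Steps

Step 1
Reactants: 1 3-(OTBS)propanal; 2 nitromethane
Product: 4 (E)-4-(OTBS)-1-nitrobut-1-ene, via nitro alcohol 3 (not isolated)
Conditions: MeNO2, KOt-Bu (cat.), THF/t-BuOH, 0 °C; then MsCl, Et3N, CH2Cl2, −10 °C
Reagents that add atoms: none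
Why: Henry addition followed by mesylation and E1cB elimination (nitroaldol condensation); the conjugated E nitroalkene is the thermodynamic isomer.

Step 2
Reactants: 5 (OTBS)acetaldehyde; 4 (E)-4-(OTBS)-1-nitrobut-1-ene
Product: 6 (2S,3R)-2,5-bis(OTBS)-3-(nitromethyl)pentanal
Conditions: 5 (1.5 equiv), (R)-2-[diphenyl(trimethylsilyloxy)methyl]pyrrolidine (10 mol %), ClCH2CO2H (20 mol %), CH2Cl2, 0 °C to rt
Reagents that add atoms: none
Why: Enamine Michael addition catalysed by a diarylprolinol silyl ether: the E enamine of 5 is attacked on the face away from the diarylsilyloxymethyl group through the acyclic synclinal transition state, which gives the syn adduct and, with the R catalyst, the 2S,3R configuration (C6 and C7 of the target, oxygen and side chain anti in the later ring).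

Step 3
Reactants: 7 but-3-en-1-ol
Product: 8 but-3-en-1-yl pivalate
Conditions: PivCl, pyridine, DMAP (cat.), CH2Cl2, 0 °C
Reagents that add atoms: pivaloyl chloride CC(C)(C)C(=O)Cl
Why: Acylation of a primary alcohol; the pivalate survives amine catalysis, the Nef reaction and the organocerium addition and is later removed reductively.

Step 4
Reactants: 8 but-3-en-1-yl pivalate; 9 (E)-but-2-enal
Product: 10 (E)-5-oxopent-3-en-1-yl pivalate
Conditions: 9 (5 equiv), second-generation Grubbs catalyst (3 mol %), CH2Cl2, 40 °C
Reagents that add atoms: none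
Why: Olefin cross-metathesis of a terminal alkene with excess crotonaldehyde; propene is lost and the E enal is the thermodynamic product.

Step 5
Reactants: 6 (2S,3R)-2,5-bis(OTBS)-3-(nitromethyl)pentanal; 10 (E)-5-oxopent-3-en-1-yl pivalate
Product: 12 cyclohexene enal (3R,6R,7R; C4 CHO; C8 NO2; C3 CH2CH2OPiv; C6 OTBS; C7 CH2CH2OTBS), via nitro dialdehyde 11 (not isolated)
Conditions: 6 freed of the R catalyst, (S)-2-[diphenyl(trimethylsilyloxy)methyl]pyrrolidine (20 mol %), PhCO2H (20 mol %), toluene, 0 °C to rt
Reagents that add atoms: none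
Why: Iminium-activated nitro-Michael addition of 6 to 10 followed by intramolecular enamine aldol condensation (the later stages of an Enders-type organocascade, run separately): the S catalyst shields one face of the enal so that C3 forms with its chain cis to the C7 chain (the R catalyst of step 2 would give the C3 epimer), the aldol condensation closes C4–C5 (6-enolexo) to the conjugated enal, and the nitro-bearing C8 may form as a mixture because it becomes a ketone.

Step 6
Reactants: 12 cyclohexene enal
Product: 13 allylic alcohol (3R,6R,7R; C4 CH2OH; C8 NO2)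
Conditions: NaBH4, CeCl3·7H2O, MeOH, −40 °C
Reagents that add atoms: none
Why: Luche 1,2-reduction of the enal; the nitro group and the pivalate are untouched.

Step 7
Reactants: 13 allylic alcohol
Product: 14 silyl ether (3R,6R,7R; C4 CH2OTBDPS; C8 NO2)
Conditions: TBDPSCl, imidazole, DMF, 0 °C to rt
Reagents that add atoms: tert-butyl(chloro)diphenylsilane CC(C)(C)[Si](Cl)(c1ccccc1)c1ccccc1
Why: Silylation of the primary allylic alcohol; TBDPS is chosen to outlast both TBS ethers until the last step.

Step 8
Reactants: 14 silyl ether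
Product: 16 ketone (3R,6R,7S; C8 oxo; C3 CH2CH2OPiv; C4 CH2OTBDPS; C6 OTBS; C7 CH2CH2OTBS), via sodium nitronate 15 (not isolated)
Conditions: NaOMe, MeOH, 0 °C; then TiCl3 (aq), NH4OAc, THF/H2O, pH 5–6, 0 °C to rt
Reagents that add atoms: water O
Why: McMurry variant of the Nef reaction: the nitronate is reduced by trivalent titanium to the imine, which hydrolyses in the buffered medium to the β,γ-unsaturated ketone without moving the double bond or epimerising C3 and C7; the ketone is used at once.

Step 9
Reactants: 17 bromoacetone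
Product: 19 (Z)-1-bromo-2-(methoxymethoxy)prop-1-ene, via potassium enolate 18 (not isolated)
Conditions: KN(SiMe3)2, THF/DMPU, −78 °C; MOMCl, −78 to 0 °C
Reagents that add atoms: chloromethyl methyl ether COCCl
Why: O-alkylation of a potassium enolate by a hard electrophile; deprotonation occurs at the more acidic bromomethyl group and the enolate with bromine syn to oxygen and anti to methyl (Z) is expected to prevail; any E isomer is removed by distillation and would not give a stable lithium reagent.

Step 10
Reactants: 16 ketone; 19 (Z)-1-bromo-2-(methoxymethoxy)prop-1-ene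
Product: 20 tertiary alcohol (3R,6R,7S,8R; C8 OH and (Z)-CH=C(CH3)OMOM; C3 CH2CH2OPiv)
Conditions: 19, t-BuLi (2 equiv), Et2O, −78 °C; CeCl3, THF, −78 °C; then 16, −78 °C; NH4Cl (aq)
Reagents that add atoms: none
Why: Bromine–lithium exchange with retention gives the cis-β-alkoxy alkenyllithium (held by O–Li chelation) and transmetalation to cerium gives a weakly basic nucleophile that adds to the enolisable β,γ-unsaturated ketone without deprotonation; equatorial attack, trans to the two equatorial α-substituents, is expected for this bulky Z-alkenyl reagent and gives the 8R carbinol in which the alkenyl group is trans to the C3 chain, as the rearrangement requires.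

Step 11
Reactants: 20 tertiary alcohol
Product: 21 TMS ether (3R,6R,7S,8R; C8 OTMS)
Conditions: 1-(trimethylsilyl)imidazole, CH2Cl2, rt
Reagents that add atoms: 1-(trimethylsilyl)imidazole C[Si](C)(C)n1ccnc1
Why: Silylation of the hindered tertiary alcohol under neutral conditions so that the γ-hydroxy aldehyde of step 13 cannot close to a lactol.

Step 12
Reactants: 21 TMS ether
Product: 22 primary alcohol (3R,6R,7S,8R; C3 CH2CH2OH)
Conditions: i-Bu2AlH, CH2Cl2, −78 °C; KNaC4H4O6 (aq)
Reagents that add atoms: none
Why: Reductive cleavage of the pivalate at low temperature; silyl ethers and the enol ether are inert to the hydride.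

Step 13
Reactants: 22 primary alcohol
Product: 23 aldehyde (3R,6R,7S,8R; C3 CH2CHO)
Conditions: Dess–Martin periodinane, NaHCO3, CH2Cl2, 0 °C
Reagents that add atoms: none
Why: Dess–Martin oxidation under buffered, non-acidic conditions that spare the enol ether and the tertiary silyl ether.

Step 14
Reactants: 23 aldehyde
Product: 25 bis(enol ether) (3R,6R,7S,8R; C3 CH=CHOMOM; C8 OTMS), via potassium enolate 24 (not isolated)
Conditions: KN(SiMe3)2, THF, −78 °C; MOMCl, DMPU, −78 to −20 °C
Reagents that add atoms: chloromethyl methyl ether COCCl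
Why: The kinetic potassium enolate of the aldehyde is O-alkylated by the hard electrophile, which brings the C1 oxygen into the diene as an enol ether; the E/Z ratio does not matter because C1 ends as a ketone.

Step 15
Reactants: 25 bis(enol ether)
Product: 26 cyclohexenol (3R,6R,7S,8R; C8 OH and (Z)-CH=C(CH3)OMOM; C3 CH=CHOMOM; C4 CH2OTBDPS; C6 OTBS; C7 CH2CH2OTBS)
Conditions: K2CO3, MeOH, 0 °C
Reagents that add atoms: none
Why: Mild methanolysis of the tertiary trimethylsilyl ether; enol ethers and the bulkier silyl ethers are stable to carbonate in methanol.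

Step 16
Reactants: 26 cyclohexenol
Product: 29 cyclodeca-2,4-dien-8-one (2E,4E,6R,7S,10S; C1 OMOM; C10 CH3 and OMOM), via potassium alkoxide 27 (not isolated), via potassium enolate 28 (not isolated)
Conditions: KH, 18-crown-6, THF, −20 to 0 °C; then into AcOH/THF, −78 °C
Reagents that add atoms: none
Why: KH with 18-crown-6 gives the dissociated alkoxide 27, whose diene C10=C9–C8–C3–C2=C1 undergoes an anionic oxy-Cope [3,3] shift in which C3–C8 (weakened by the oxyanion and allylic to both C4=C5 and C1=C2) breaks as C1–C10 forms, giving enolate 28, which is protonated at C9 on cold quench. The closest known reaction type is the anionic oxy-Cope ring expansion of trans-1,2-dialkenylcyclohexanols to (E)-cyclodec-5-enones. The ten-membered ring is not closed by a cyclisation but grows out of the cyclohexene by four atoms through a six-membered chair transition state, suprafacial on both allyl units. Because the two alkenyl groups are trans, only one chair is possible, the one with C7 and C4 equatorial on the breaking bond and the alkoxide axial; it coincides with the cyclohexene half-chair that keeps the C6 silyloxy group and the C7 chain equatorial, so the reactive conformer is the ground-state conformer. C4 equatorial gives the E C2=C3 olefin, and the ring-cis C4=C5 olefin is carried over unchanged. C10 is set by the Z enol ether, which places OMOM axial and methyl equatorial in this chair and leads to 10S; C1 forms as a mixture that is erased in step 20. The step needs the [3,3] path to win over fragmentation–recombination, over the boat-like shift through C4=C5 and over β-elimination of the C10 alkoxy group from 28 (its C–O bond is aligned with the enolate π system); the doubly allylic breaking bond allows a low temperature, and the inverse cold acid quench and immediate reduction (step 17) guard the β-alkoxy ketone.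

Step 17
Reactants: 29 cyclodeca-2,4-dien-8-one
Product: 30 alcohol (2E,4E,6R,7R,8R,10S; C8 OH)
Conditions: (S)-2-methyl-CBS-oxazaborolidine, catecholborane, toluene, −78 °C
Reagents that add atoms: none
Why: Corey–Bakshi–Shibata reduction: with branched C7 as the large flank and C9H2 as the small one, the S catalyst should deliver hydride to give the 8R alcohol (oxygen syn to the C7 chain); the low temperature protects the β-alkoxy ketone.

Step 18
Reactants: 30 alcohol
Product: 31 isobutyrate (2E,4E,6R,7R,8R,10S; C8 OC(O)CH(CH3)2)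
Conditions: (i-PrCO)2O, DMAP, Et3N, CH2Cl2, 0 °C to rt
Reagents that add atoms: isobutyric anhydride CC(C)C(=O)OC(=O)C(C)C
Why: DMAP-catalysed acylation of the secondary alcohol; the ester goes on now because no later step uses a strong base.

Step 19
Reactants: 31 isobutyrate
Product: 33 diol (2E,4E,6R,7R,8R,10S; C1 OH; C10 OH), via bis(bromomethyl) ether 32 (not isolated)
Conditions: Me2BBr, CH2Cl2, −78 °C; then NaHCO3 (aq)/THF, 0 °C
Reagents that add atoms: none
Why: Dimethylboron bromide cleaves methoxymethyl ethers at −78 °C by attack at the terminal methoxy oxygen, so the allylic C1–O and tertiary C10–O bonds are not ionised, and the bromomethyl ethers hydrolyse on bicarbonate work-up; silyl ethers and the ester survive.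

Step 20
Reactants: 33 diol
Product: 34 hydroxy dienone (2E,4E,6R,7R,8R,10S; C1 oxo; C10 OH)
Conditions: MnO2, CH2Cl2, rt
Reagents that add atoms: none
Why: MnO2 oxidises only the allylic (dienylic) secondary alcohol at C1; the tertiary C10 hydroxyl cannot react, and both C1 epimers converge.

Step 21
Reactants: 34 hydroxy dienone
Product: 35 furanone macrocycle (4Z,6R,7R,8R,10S; O bridge C3–C10; C1 oxo; C2=C3)
Conditions: Pd(OAc)2 (20 mol %), O2 (1 atm), DMSO, 40 °C
Reagents that add atoms: none
Why: Wacker-type 5-endo oxypalladation of the α′-hydroxy enone at C3 followed by β-hydride elimination of the C3 hydrogen, which is syn to palladium after anti addition, gives the 3(2H)-furanone (a known oxidative cyclisation of α′-hydroxy enones under divalent palladium with O2 as terminal oxidant); the E olefin places the C10 oxygen next to the hydrogen it replaces.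

Step 22
Reactants: 35 furanone macrocycle
Product: 36 primary alcohol (4Z,6R,7R,8R,10S; C7 CH2CH2OH)
Conditions: HF·pyridine, pyridine, THF, 0 °C
Reagents that add atoms: none
Why: Buffered HF·pyridine removes the primary TBS ether faster than the secondary allylic one and far faster than the TBDPS ether.

Step 23
Reactants: 36 primary alcohol
Product: 37 aldehyde (4Z,6R,7R,8R,10S; C7 CH2CHO)
Conditions: Dess–Martin periodinane, NaHCO3, CH2Cl2, 0 °C
Reagents that add atoms: none
Why: Dess–Martin oxidation of the only free hydroxyl; the new aldehyde has no stereocentre at its α-carbon.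

Step 24
Reactants: 37 aldehyde
Product: 39 2-substituted acrolein (4Z,6R,7R,8R,10S; C7 C(=CH2)CHO), via Mannich base 38 (not isolated)
Conditions: CH2=NMe2+ I−, Et3N, CH2Cl2, rt
Reagents that add atoms: N,N-dimethylmethyleneiminium iodide C=[N+](C)C.[I-]
Why: Mannich reaction of the aldehyde with the iminium salt and β-elimination of dimethylamine (α-methylenation) installs C13 under amine-base conditions that do not enolise the C8 ester.

Step 25
Reactants: 39 2-substituted acrolein
Product: 40 acrylic acid (4Z,6R,7R,8R,10S; C7 C(=CH2)CO2H)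
Conditions: NaClO2, NaH2PO4, 2-methyl-2-butene, t-BuOH/H2O, 0 °C
Reagents that add atoms: sodium chlorite [Na+].[O-]Cl=O
Why: Pinnick oxidation of the enal with a hypochlorite scavenger; the olefins and the furanone are not attacked.

Step 26
Reactants: 40 acrylic acid
Product: 42 target CNP0176924.2 (6R,7R,8R,10S), via hydroxy acid 41 (not isolated)
Conditions: HF·pyridine, THF, 0 °C to rt
Reagents that add atoms: none
Why: Fluoride-mediated removal of the C6 TBS and C15 TBDPS ethers; the freed C6 hydroxyl and the C12 acid close the trans γ-lactone spontaneously in the mildly acidic medium (5-exo-trig acyl substitution) and the primary C15 hydroxyl stays free.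

## Compound list

1 | 3-(tert-butyldimethylsilyloxy)propanal | O=CCCO[Si](C)(C)C(C)(C)C | starting material
2 | nitromethane | C[N+](=O)[O-] | starting material
3 | 4-(OTBS)-1-nitrobutan-2-ol (racemic) | OC(C[N+](=O)[O-])CCO[Si](C)(C)C(C)(C)C | intermediate
4 | (E)-4-(OTBS)-1-nitrobut-1-ene | [O-][N+](=O)/C=C/CCO[Si](C)(C)C(C)(C)C | intermediate
5 | (tert-butyldimethylsilyloxy)acetaldehyde | O=CCO[Si](C)(C)C(C)(C)C | starting material
6 | (2S,3R)-2,5-bis(OTBS)-3-(nitromethyl)pentanal | O=C[C@@H](O[Si](C)(C)C(C)(C)C)[C@H](CCO[Si](C)(C)C(C)(C)C)C[N+](=O)[O-] | intermediate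
7 | but-3-en-1-ol | C=CCCO | starting material
8 | but-3-en-1-yl pivalate | C=CCCOC(=O)C(C)(C)C | intermediate
9 | (E)-but-2-enal | C/C=C/C=O | starting material
10 | (E)-5-oxopent-3-en-1-yl pivalate | O=C/C=C/CCOC(=O)C(C)(C)C | intermediate
11 | (2S,3R,5R)-2-(OTBS)-3-[2-(OTBS)ethyl]-4-nitro-5-[2-(pivaloyloxy)ethyl]heptanedial, C4 epimers | O=CC[C@@H](CCOC(=O)C(C)(C)C)C([N+](=O)[O-])[C@@H](CCO[Si](C)(C)C(C)(C)C)[C@H](O[Si](C)(C)C(C)(C)C)C=O | intermediate
12 | cyclohex-4-ene (ring C3–C8), 3R,6R,7R: C3 2-(pivaloyloxy)ethyl, C4 formyl, C6 OTBS, C7 2-(OTBS)ethyl, C8 nitro (epimers) | CC(C)(C)C(=O)OCC[C@@H]1C(C=O)=C[C@@H](O[Si](C)(C)C(C)(C)C)[C@H](CCO[Si](C)(C)C(C)(C)C)C1[N+](=O)[O-] | intermediate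
13 | as 12 with C4 hydroxymethyl (3R,6R,7R) | CC(C)(C)C(=O)OCC[C@@H]1C(CO)=C[C@@H](O[Si](C)(C)C(C)(C)C)[C@H](CCO[Si](C)(C)C(C)(C)C)C1[N+](=O)[O-] | intermediate
14 | as 13 with C4 CH2OTBDPS (3R,6R,7R) | CC(C)(C)C(=O)OCC[C@@H]1C(CO[Si](c2ccccc2)(c2ccccc2)C(C)(C)C)=C[C@@H](O[Si](C)(C)C(C)(C)C)[C@H](CCO[Si](C)(C)C(C)(C)C)C1[N+](=O)[O-] | intermediate
15 | sodium nitronate of 14 | CC(C)(C)C(=O)OCC[C@@H]1C(CO[Si](c2ccccc2)(c2ccccc2)C(C)(C)C)=C[C@@H](O[Si](C)(C)C(C)(C)C)[C@H](CCO[Si](C)(C)C(C)(C)C)C1=[N+]([O-])[O-].[Na+] | intermediate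
16 | cyclohex-4-en-8-one (ring C3–C8), 3R,6R,7S: C3 2-(pivaloyloxy)ethyl, C4 CH2OTBDPS, C6 OTBS, C7 2-(OTBS)ethyl | CC(C)(C)C(=O)OCC[C@@H]1C(CO[Si](c2ccccc2)(c2ccccc2)C(C)(C)C)=C[C@@H](O[Si](C)(C)C(C)(C)C)[C@H](CCO[Si](C)(C)C(C)(C)C)C1=O | intermediate
17 | bromoacetone | CC(=O)CBr | starting material
18 | potassium (Z)-1-bromoprop-1-en-2-olate | Br/C=C(/C)[O-].[K+] | intermediate
19 | (Z)-1-bromo-2-(methoxymethoxy)prop-1-ene | Br/C=C(/C)OCOC | intermediate
20 | cyclohex-4-en-8-ol, 3R,6R,7S,8R: C8 OH and (Z)-2-(methoxymethoxy)prop-1-enyl, C3 2-(pivaloyloxy)ethyl, C4 CH2OTBDPS, C6 OTBS, C7 2-(OTBS)ethyl | CC(C)(C)C(=O)OCC[C@@H]1C(CO[Si](c2ccccc2)(c2ccccc2)C(C)(C)C)=C[C@@H](O[Si](C)(C)C(C)(C)C)[C@H](CCO[Si](C)(C)C(C)(C)C)[C@@]1(O)/C=C(/C)OCOC | intermediate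
21 | C8 trimethylsilyl ether of 20 | CC(C)(C)C(=O)OCC[C@@H]1C(CO[Si](c2ccccc2)(c2ccccc2)C(C)(C)C)=C[C@@H](O[Si](C)(C)C(C)(C)C)[C@H](CCO[Si](C)(C)C(C)(C)C)[C@@]1(O[Si](C)(C)C)/C=C(/C)OCOC | intermediate
22 | as 21 with C3 2-hydroxyethyl | OCC[C@@H]1C(CO[Si](c2ccccc2)(c2ccccc2)C(C)(C)C)=C[C@@H](O[Si](C)(C)C(C)(C)C)[C@H](CCO[Si](C)(C)C(C)(C)C)[C@@]1(O[Si](C)(C)C)/C=C(/C)OCOC | intermediate
23 | as 21 with C3 2-oxoethyl | O=CC[C@@H]1C(CO[Si](c2ccccc2)(c2ccccc2)C(C)(C)C)=C[C@@H](O[Si](C)(C)C(C)(C)C)[C@H](CCO[Si](C)(C)C(C)(C)C)[C@@]1(O[Si](C)(C)C)/C=C(/C)OCOC | intermediate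
24 | potassium enolate of 23 (C1=C2, E/Z) | [K+].[O-]C=C[C@@H]1C(CO[Si](c2ccccc2)(c2ccccc2)C(C)(C)C)=C[C@@H](O[Si](C)(C)C(C)(C)C)[C@H](CCO[Si](C)(C)C(C)(C)C)[C@@]1(O[Si](C)(C)C)/C=C(/C)OCOC | intermediate
25 | as 21 with C3 2-(methoxymethoxy)ethenyl (E/Z) | COCOC=C[C@@H]1C(CO[Si](c2ccccc2)(c2ccccc2)C(C)(C)C)=C[C@@H](O[Si](C)(C)C(C)(C)C)[C@H](CCO[Si](C)(C)C(C)(C)C)[C@@]1(O[Si](C)(C)C)/C=C(/C)OCOC | intermediate
26 | cyclohex-4-en-8-ol, 3R,6R,7S,8R: C8 OH and (Z)-2-(methoxymethoxy)prop-1-enyl, C3 2-(methoxymethoxy)ethenyl (E/Z), C4 CH2OTBDPS, C6 OTBS, C7 2-(OTBS)ethyl | COCOC=C[C@@H]1C(CO[Si](c2ccccc2)(c2ccccc2)C(C)(C)C)=C[C@@H](O[Si](C)(C)C(C)(C)C)[C@H](CCO[Si](C)(C)C(C)(C)C)[C@@]1(O)/C=C(/C)OCOC | intermediate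
27 | potassium alkoxide of 26 | COCOC=C[C@@H]1C(CO[Si](c2ccccc2)(c2ccccc2)C(C)(C)C)=C[C@@H](O[Si](C)(C)C(C)(C)C)[C@H](CCO[Si](C)(C)C(C)(C)C)[C@@]1([O-])/C=C(/C)OCOC.[K+] | intermediate
28 | potassium C8=C9 enolate of 29 (6R,7S,10S) | CC(C)(C)[Si](C)(C)O[C@@H]1/C=C(/CO[Si](c2ccccc2)(c2ccccc2)C(C)(C)C)\C=C\C(OCOC)[C@@](C)(OCOC)/C=C(\[O-])[C@H]1CCO[Si](C)(C)C(C)(C)C.[K+] | intermediate
29 | cyclodeca-2,4-dien-8-one (ring C1–C10), 2E,4E (C3 and C6 cis on C4=C5),6R,7S,10S: C1 OMOM (epimers), C4 CH2OTBDPS, C6 OTBS, C7 2-(OTBS)ethyl, C10 methyl and OMOM | CC(C)(C)[Si](C)(C)O[C@@H]1/C=C(/CO[Si](c2ccccc2)(c2ccccc2)C(C)(C)C)\C=C\C(OCOC)[C@@](C)(OCOC)CC(=O)[C@H]1CCO[Si](C)(C)C(C)(C)C | intermediate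
30 | 8R alcohol of 29 (6R,7R,8R,10S) | CC(C)(C)[Si](C)(C)O[C@@H]1/C=C(/CO[Si](c2ccccc2)(c2ccccc2)C(C)(C)C)\C=C\C(OCOC)[C@@](C)(OCOC)C[C@@H](O)[C@H]1CCO[Si](C)(C)C(C)(C)C | intermediate
31 | C8 isobutyrate of 30 (6R,7R,8R,10S) | CC(C)(C)[Si](C)(C)O[C@@H]1/C=C(/CO[Si](c2ccccc2)(c2ccccc2)C(C)(C)C)\C=C\C(OCOC)[C@@](C)(OCOC)C[C@@H](OC(=O)C(C)C)[C@H]1CCO[Si](C)(C)C(C)(C)C | intermediate
32 | as 31 with bromomethyl ethers on the C1 and C10 oxygens | CC(C)(C)[Si](C)(C)O[C@@H]1/C=C(/CO[Si](c2ccccc2)(c2ccccc2)C(C)(C)C)\C=C\C(OCBr)[C@@](C)(OCBr)C[C@@H](OC(=O)C(C)C)[C@H]1CCO[Si](C)(C)C(C)(C)C | intermediate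
33 | as 31 with free C1 (epimers) and C10 hydroxyls (6R,7R,8R,10S) | CC(C)(C)[Si](C)(C)O[C@@H]1/C=C(/CO[Si](c2ccccc2)(c2ccccc2)C(C)(C)C)\C=C\C(O)[C@@](C)(O)C[C@@H](OC(=O)C(C)C)[C@H]1CCO[Si](C)(C)C(C)(C)C | intermediate
34 | cyclodeca-2,4-dien-1-one, 2E,4E,6R,7R,8R,10S: C10 OH and methyl, C8 isobutyrate, C4 CH2OTBDPS, C6 OTBS, C7 2-(OTBS)ethyl | CC(C)(C)[Si](C)(C)O[C@@H]1/C=C(/CO[Si](c2ccccc2)(c2ccccc2)C(C)(C)C)\C=C\C(=O)[C@@](C)(O)C[C@@H](OC(=O)C(C)C)[C@H]1CCO[Si](C)(C)C(C)(C)C | intermediate
35 | furanone macrocycle, 4Z,6R,7R,8R,10S: oxygen bridge C3–C10, C1 oxo, C2=C3, C4 CH2OTBDPS, C6 OTBS, C7 2-(OTBS)ethyl, C8 isobutyrate | CC(C)(C)[Si](C)(C)O[C@@H]1/C=C(/CO[Si](c3ccccc3)(c3ccccc3)C(C)(C)C)C2=CC(=O)[C@](C)(C[C@@H](OC(=O)C(C)C)[C@H]1CCO[Si](C)(C)C(C)(C)C)O2 | intermediate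
36 | as 35 with C7 2-hydroxyethyl | CC(C)(C)[Si](C)(C)O[C@@H]1/C=C(/CO[Si](c3ccccc3)(c3ccccc3)C(C)(C)C)C2=CC(=O)[C@](C)(C[C@@H](OC(=O)C(C)C)[C@H]1CCO)O2 | intermediate
37 | as 35 with C7 2-oxoethyl | CC(C)(C)[Si](C)(C)O[C@@H]1/C=C(/CO[Si](c3ccccc3)(c3ccccc3)C(C)(C)C)C2=CC(=O)[C@](C)(C[C@@H](OC(=O)C(C)C)[C@H]1CC=O)O2 | intermediate
38 | as 37 with a dimethylaminomethyl group on C11 (epimers) | CC(C)(C)[Si](C)(C)O[C@@H]1/C=C(/CO[Si](c3ccccc3)(c3ccccc3)C(C)(C)C)C2=CC(=O)[C@](C)(C[C@@H](OC(=O)C(C)C)[C@H]1C(CN(C)C)C=O)O2 | intermediate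
39 | as 35 with C7 1-formylethenyl (C11=C13, C12 aldehyde) | CC(C)(C)[Si](C)(C)O[C@@H]1/C=C(/CO[Si](c3ccccc3)(c3ccccc3)C(C)(C)C)C2=CC(=O)[C@](C)(C[C@@H](OC(=O)C(C)C)[C@H]1C(=C)C=O)O2 | intermediate
40 | as 35 with C7 1-carboxyethenyl (C12 acid) | CC(C)(C)[Si](C)(C)O[C@@H]1/C=C(/CO[Si](c3ccccc3)(c3ccccc3)C(C)(C)C)C2=CC(=O)[C@](C)(C[C@@H](OC(=O)C(C)C)[C@H]1C(=C)C(=O)O)O2 | intermediate
41 | hydroxy acid, 4Z,6R,7S,8R,10S: C6 OH, C15 OH, C7 1-carboxyethenyl, C8 isobutyrate | O[C@@H]1/C=C(/CO)C2=CC(=O)[C@](C)(C[C@@H](OC(=O)C(C)C)[C@H]1C(=C)C(=O)O)O2 | intermediate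
42 | CNP0176924.2 (6R,7R,8R,10S) | C=C1C(=O)O[C@@H]2/C=C(/CO)C3=CC(=O)[C@](C)(C[C@@H](OC(=O)C(C)C)[C@@H]12)O3 | target

## Step count and least certain steps

Total: 26 steps. Longest linear sequence: 23 steps (1, 2, 5–8, 10–26).

**Step 16 (key step).** The enolate 28 may expel the C10 alkoxy group by β-elimination before the quench, because that C–O bond is aligned with the enolate. The shift itself may also be slow, since both bond-forming termini carry oxygen and C10 is fully substituted, which would leave time for fragmentation. Fallback: set out from the silyl ether 25 and run the neutral, thermal siloxy-Cope rearrangement (toluene, sealed tube, 150–180 °C). It gives the trimethylsilyl enol ether F1 directly and never forms an enolate. Hydrolysis of F1 with buffered aqueous AcOH/THF at 0 °C comes back to the route at 29.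

**Step 5.** The α-silyloxy aldehyde of 6 may epimerise at C6 through its own enamine, or oligomerise, before the slow nitro-Michael addition of two aliphatic partners occurs; facial control at C3 would then also suffer. Fallback: set out from 6 and protect the aldehyde as the dimethyl acetal F2 (HC(OMe)3, pyridinium p-toluenesulfonate). Run the intermolecular nitro-Michael addition to 10 with the same S catalyst to give the acetal aldehyde F3. Unveil the aldehyde with aqueous acid and close the ring with pyrrolidinium acetate (aldol condensation), which comes back at 12.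

**Step 9.** The bromo enolate may be trapped as a mixture of geometric isomers, or may condense with itself or alkylate on carbon. Fallback: set out from 17 and form the silyl enol ether F4 by soft enolisation (TMSOTf, Et3N), where the geometry equilibrates and the Z isomer can be distilled. Cleave F4 with KOt-Bu at −78 °C to the geometrically defined potassium enolate and trap it with MOMCl, which comes back at 19.

**Step 17.** The conformation of the macrocycle, and not the catalyst, may decide the face of hydride delivery and give the 8S alcohol. Fallback: set out from 29 and accept the substrate-controlled reduction (NaBH4, MeOH, −40 °C) to the 8S alcohol F5. Invert it under Mitsunobu conditions (4-nitrobenzoic acid, PPh3, diisopropyl azodicarboxylate) to the 8R ester F6 and cleave that with K2CO3 in MeOH, which comes back at 30.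

**Step 21.** Palladium may bind the conjugated diene and go down unproductive β-hydride paths, or the 5-endo oxypalladation may not occur. Fallback: set out from 34 and separate the two events. DBU-mediated conjugate addition of the C10 hydroxyl to C3 gives the dihydrofuranone F7. Dehydrogenation of F7 with benzeneseleninic anhydride (chlorobenzene, 95 °C) comes back at 35.

## Further compounds

F1 | step 16 | (8Z)-trimethylsilyl enol ether of 29 (C8 OTMS, C8=C9; 6R,7S,10S) | CC(C)(C)[Si](C)(C)O[C@@H]1/C=C(/CO[Si](c2ccccc2)(c2ccccc2)C(C)(C)C)\C=C\C(OCOC)[C@@](C)(OCOC)/C=C(\O[Si](C)(C)C)[C@H]1CCO[Si](C)(C)C(C)(C)C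
F2 | step 5 | (2S,3R)-1,1-dimethoxy-2,5-bis(OTBS)-3-(nitromethyl)pentane | COC(OC)[C@@H](O[Si](C)(C)C(C)(C)C)[C@H](CCO[Si](C)(C)C(C)(C)C)C[N+](=O)[O-]
F3 | step 5 | nitro-Michael adduct of F2 and 10 (dimethyl acetal of 11) | COC(OC)[C@@H](O[Si](C)(C)C(C)(C)C)[C@H](CCO[Si](C)(C)C(C)(C)C)C([N+](=O)[O-])[C@H](CCOC(=O)C(C)(C)C)CC=O
F4 | step 9 | (Z)-[(1-bromoprop-1-en-2-yl)oxy]trimethylsilane | Br/C=C(/C)O[Si](C)(C)C
F5 | step 17 | 8S epimer of 30 | CC(C)(C)[Si](C)(C)O[C@@H]1/C=C(/CO[Si](c2ccccc2)(c2ccccc2)C(C)(C)C)\C=C\C(OCOC)[C@@](C)(OCOC)C[C@H](O)[C@H]1CCO[Si](C)(C)C(C)(C)C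
F6 | step 17 | 8R 4-nitrobenzoate of 30 | CC(C)(C)[Si](C)(C)O[C@@H]1/C=C(/CO[Si](c2ccccc2)(c2ccccc2)C(C)(C)C)\C=C\C(OCOC)[C@@](C)(OCOC)C[C@@H](OC(=O)c2ccc(cc2)[N+](=O)[O-])[C@H]1CCO[Si](C)(C)C(C)(C)C
F7 | step 21 | 2,3-dihydro analogue of 35 (C3 sp3, epimers) | CC(C)(C)[Si](C)(C)O[C@@H]1/C=C(/CO[Si](c3ccccc3)(c3ccccc3)C(C)(C)C)C2CC(=O)[C@](C)(C[C@@H](OC(=O)C(C)C)[C@H]1CCO[Si](C)(C)C(C)(C)C)O2
A1 | alternative 1 | furanone macrocycle with free C6 hydroxyl, C7 ethynyl, C8 isobutyrate, C15 OTBS | C#C[C@H]1[C@H](O)/C=C(/CO[Si](C)(C)C(C)(C)C)C2=CC(=O)[C@](C)(C[C@H]1OC(=O)C(C)C)O2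
A2 | alternative 1 | C15 TBS ether of the target | C=C1C(=O)O[C@@H]2/C=C(/CO[Si](C)(C)C(C)(C)C)C3=CC(=O)[C@](C)(C[C@@H](OC(=O)C(C)C)[C@@H]12)O3
A3 | alternative 2 | open-chain C1 aldoxime with C2=C3 vinyl group, lactone in place | O/N=C/[C@@](C)(O[Si](CC)(CC)CC)C[C@@H](O[Si](C)(C)C(C)(C)C)[C@H]1CC(=O)O[C@@H]1/C=C(CO[Si](C)(C)C(C)(C)C)\C=C
A4 | alternative 2 | bridged isoxazoline macrocycle | C1C(=O)O[C@@H]2/C=C(/CO[Si](C)(C)C(C)(C)C)[C@@H]3CC(=NO3)[C@@](C)(O[Si](CC)(CC)CC)C[C@@H](O[Si](C)(C)C(C)(C)C)[C@@H]12
A5 | alternative 3 | eleven-membered α-chloro sulfone (S between C4 and C5, Cl on C5) | COC(=O)C[C@H]1[C@H](O[Si](C)(C)C(C)(C)C)C(Cl)S(=O)(=O)C(C)C2=CC(=O)[C@@](C)(O2)C[C@H]1O[Si](C)(C)C(C)(C)C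
A6 | alternative 3 | ten-membered carbocycle with C4=C5 and C15 methyl | COC(=O)C[C@H]1[C@H](O[Si](C)(C)C(C)(C)C)/C=C(/C)C2=CC(=O)[C@@](C)(O2)C[C@H]1O[Si](C)(C)C(C)(C)C
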